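**Retrosynthetic overview**
1. The target ring is a 2-allyl-4,5-dimethoxycyclohexa-2,5-dienone. Its C1 carbonyl, C6–H, C5–OMe and C4–O bond match atom for atom the C2(=O), C3–H, C4–OMe and O1–C5 bond of a 5-substituted 4-methoxyfuran-2(5H)-one (methyl tetronate), so only C2 and C3 are missing.
2. Key disconnection: C3–C4 and C1–C2, a Michael–Dieckmann annulation of the tetronate C5 anion with allyl acrylate. The lactone ring is exchanged for the six-membered carbocycle, the only ring formed in the route.
3. Endgame: the allyl ester first activates C2 for allylation, then serves as a traceless handle for palladium-catalysed decarboxylative dehydrogenation (C2=C3). O-Methylation of the C4 carbinol and desilylation finish.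
4. The tetronate comes from an α-methyl aldehyde (Evans alkylation with a silylated vanillyl bromide) by propiolate addition and methoxide-induced cyclisation. The side-chain stereocentre set there directs the new quaternary centre C4.

Key step: step 9

Remark: Ar = 3-methoxy-4-(triisopropylsilyloxy)phenyl. Centres that later become sp2 (carbinol carbon of 12, C5 of 14, ester-bearing carbon of 19 and 20) are carried as epimer mixtures. The phenol is carried as its triisopropylsilyl ether because this hindered aryl silyl ether should withstand the catalytic methoxide of step 8.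

**Step 1**
Reactants: 1 vanillin (4-hydroxy-3-methoxybenzaldehyde)
Product: 2 3-methoxy-4-(triisopropylsilyloxy)benzaldehyde
Conditions: i-Pr3SiCl, imidazole, DMF, rt
Reagents that add atoms: chlorotriisopropylsilane, CC(C)[Si](Cl)(C(C)C)C(C)C
Why: Imidazole-assisted silylation of the phenol is standard and leaves the aldehyde untouched.

**Step 2**
Reactants: 2 3-methoxy-4-(triisopropylsilyloxy)benzaldehyde
Product: 3 [3-methoxy-4-(triisopropylsilyloxy)phenyl]methanol
Conditions: NaBH4, MeOH, 0 °C
Reagents that add atoms: none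
Why: Borohydride reduction of an aryl aldehyde to the benzylic alcohol, with the silyl and methyl ethers inert.

**Step 3**
Reactants: 3 [3-methoxy-4-(triisopropylsilyloxy)phenyl]methanol
Product: 4 4-(bromomethyl)-2-methoxy-1-(triisopropylsilyloxy)benzene
Conditions: CBr4, PPh3, CH2Cl2, 0 °C
Reagents that add atoms: carbon tetrabromide, BrC(Br)(Br)Br
Why: Appel bromination of the benzylic alcohol runs under neutral conditions that spare the aryl silyl ether; the bromide is used at once.

**Step 4**
Reactants: 5 (S)-4-benzyl-3-propionyloxazolidin-2-one; 4 4-(bromomethyl)-2-methoxy-1-(triisopropylsilyloxy)benzene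
Product: 7 (4S)-4-benzyl-3-[(2R)-3-Ar-2-methylpropanoyl]oxazolidin-2-one, via sodium enolate 6 (not isolated)
Conditions: NaN(SiMe3)2, THF, −78 °C; then 4, −78 to −40 °C
Reagents that add atoms: none
Why: Evans asymmetric alkylation, in which the chelated (Z)-enolate 6 is benzylated on the face opposite the C4 benzyl group of the auxiliary and so sets the (R) methyl-bearing centre.

**Step 5**
Reactants: 7 (4S)-4-benzyl-3-[(2R)-3-Ar-2-methylpropanoyl]oxazolidin-2-one
Product: 8 (2R)-3-Ar-2-methylpropan-1-ol
Conditions: LiBH4, MeOH (1 equiv), THF, 0 °C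
Reagents that add atoms: none
Why: Reductive cleavage of the N-acyl oxazolidinone at the exocyclic carbonyl gives the primary alcohol without touching the stereocentre and returns the auxiliary.

**Step 6**
Reactants: 8 (2R)-3-Ar-2-methylpropan-1-ol
Product: 9 (2R)-3-Ar-2-methylpropanal
Conditions: Dess–Martin periodinane, NaHCO3, CH2Cl2, 0 °C to rt
Reagents that add atoms: none
Why: Buffered Dess–Martin oxidation should give the α-branched aldehyde without epimerisation; it is used crude in step 7.

**Step 7**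
Reactants: 10 methyl propiolate; 9 (2R)-3-Ar-2-methylpropanal
Product: 12 methyl (5R)-6-Ar-4-hydroxy-5-methylhex-2-ynoate (C4 epimers), via lithium acetylide 11 (not isolated)
Conditions: LiN(SiMe3)2, THF, −78 °C; then 9, −78 °C; AcOH quench
Reagents that add atoms: none
Why: 1,2-Addition of the lithium acetylide of methyl propiolate (kept at −78 °C) to the aldehyde; the new carbinol centre need not be controlled because it becomes sp2 in step 9.

**Step 8**
Reactants: 12 methyl (5R)-6-Ar-4-hydroxy-5-methylhex-2-ynoate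
Product: 14 4-methoxy-5-[(2R)-1-Ar-propan-2-yl]furan-2(5H)-one (C5 epimers), via methoxy enoate 13 (not isolated)
Conditions: NaOMe (0.2 equiv), MeOH, 0 °C to rt
Reagents that add atoms: methanol, CO
Why: Methoxide conjugate addition to the ynoate gives the (E)-3-methoxy enoate 13, whose hydroxyl lactonises onto the cis ester and regenerates methoxide (tetronate synthesis from γ-hydroxy ynoates), fixing the enol-ether regiochemistry.

**Step 9**
Reactants: 14 4-methoxy-5-[(2R)-1-Ar-propan-2-yl]furan-2(5H)-one; 15 allyl acrylate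
Product: 19 allyl (5R)-5-hydroxy-4-methoxy-2-oxo-5-[(2R)-1-Ar-propan-2-yl]cyclohex-3-ene-1-carboxylate (C1 epimers), via lithium furanolate 16 (not isolated), via Michael-adduct enolate 17 (not isolated), via bridged alkoxide 18 (not isolated)
Conditions: LiN(i-Pr)2 (1.05 equiv), THF, −78 °C; then 15 (slow addition), −78 to 0 °C; AcOH, −78 °C
Reagents that add atoms: none
Why: Proposed new method: LiN(i-Pr)2 removes the C5–H of 14 to give the aromatic 2-oxidofuran 16, whose C5 adds to the β-carbon of allyl acrylate (future C3–C4 bond); the ester enolate 17 then acylates on the lactone carbonyl (future C1–C2 bond) to give the 7-oxanorbornene alkoxide 18, which opens at the C–O bridge and ends as the stabilised β-keto ester enolate, a thermodynamic sink that makes any reversible C3 addition unproductive. The closest known reaction types are the Hauser–Kraus (Michael–Dieckmann) annulation of phthalide anions and the Diels–Alder route from 2-silyloxyfurans to 4-hydroxycyclohexenones; a simple 5-alkyl methyl tetronate has not been used in this way. The six-membered carbocycle closes by 6-exo-trig attack of the enolate carbon on the lactone C=O (equivalently the second bond of an asynchronous anionic [4+2]), and the lactone ring is given up in the same event. The new quaternary carbinol centre is controlled by the adjacent (R) centre: its C–H should lie in the furanolate plane syn to the C4 methoxy group to relieve A(1,3) strain, placing CH3 on one face and CH2Ar on the other, and acrylate attack on the methyl-bearing face gives the required (5R) configuration. The step needs C5 rather than C3 attack, 1,4- rather than 1,2-addition and incorporation of a single acrylate; the vinylogous position of the 2-oxidofuran, the soft acceptor and the fast intramolecular acylation under slow addition at −78 °C should secure these, and the minor carbinol epimer is to be removed by chromatography of 19 or 21.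

**Step 10**
Reactants: 19 allyl (5R)-5-hydroxy-4-methoxy-2-oxo-5-[(2R)-1-Ar-propan-2-yl]cyclohex-3-ene-1-carboxylate
Product: 20 allyl (5R)-1-allyl-5-hydroxy-4-methoxy-2-oxo-5-[(2R)-1-Ar-propan-2-yl]cyclohex-3-ene-1-carboxylate (C1 epimers)
Conditions: K2CO3, allyl bromide, acetone, rt
Reagents that add atoms: allyl bromide, C=CCBr
Why: C-Alkylation of a cyclic β-keto ester enolate under carbonate conditions that do not ionise the tertiary alcohol; the new quaternary centre is removed in step 11, so its configuration is irrelevant.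

**Step 11**
Reactants: 20 allyl (5R)-1-allyl-5-hydroxy-4-methoxy-2-oxo-5-[(2R)-1-Ar-propan-2-yl]cyclohex-3-ene-1-carboxylate
Product: 21 (4S)-2-allyl-4-hydroxy-5-methoxy-4-[(2R)-1-Ar-propan-2-yl]cyclohexa-2,5-dien-1-one
Conditions: Pd(OAc)2 (10 mol%), dppe (10 mol%), MeCN, reflux
Reagents that add atoms: none
Why: Tsuji decarboxylation–dehydrogenation, in which zerovalent palladium formed in situ ionises the allyl ester, loss of CO2 gives a π-allylpalladium enolate, and β-hydride elimination from the ring CH2 followed by release of propene gives the cross-conjugated dienone; acetonitrile and a chelating phosphine favour elimination over reductive allylation.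

**Step 12**
Reactants: 21 (4S)-2-allyl-4-hydroxy-5-methoxy-4-[(2R)-1-Ar-propan-2-yl]cyclohexa-2,5-dien-1-one
Product: 22 (4S)-2-allyl-4,5-dimethoxy-4-[(2R)-1-Ar-propan-2-yl]cyclohexa-2,5-dien-1-one
Conditions: NaH, MeI, THF, 0 °C to rt
Reagents that add atoms: iodomethane, CI
Why: Williamson methylation of the p-quinol alkoxide, placed here because 21 has no enolisable hydrogen and no retro-Claisen path, whereas an alkoxide generated in 20 could attack its non-enolisable β-keto ester.

**Step 13**
Reactants: 22 (4S)-2-allyl-4,5-dimethoxy-4-[(2R)-1-Ar-propan-2-yl]cyclohexa-2,5-dien-1-one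
Product: 23 (4S)-2-allyl-4-[(2R)-1-(4-hydroxy-3-methoxyphenyl)propan-2-yl]-4,5-dimethoxycyclohexa-2,5-dien-1-one
Conditions: Bu4NF, AcOH, THF, 0 °C
Reagents that add atoms: none
Why: Fluoride cleavage of the aryl silyl ether, buffered with acetic acid so that neither phenoxide nor basic fluoride acts on the dienone or the allyl group.

**Compound list**
1 | vanillin (4-hydroxy-3-methoxybenzaldehyde) | COc1cc(C=O)ccc1O | starting material
2 | 3-methoxy-4-(triisopropylsilyloxy)benzaldehyde | COc1cc(C=O)ccc1O[Si](C(C)C)(C(C)C)C(C)C | intermediate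
3 | [3-methoxy-4-(triisopropylsilyloxy)phenyl]methanol | COc1cc(CO)ccc1O[Si](C(C)C)(C(C)C)C(C)C | intermediate
4 | 4-(bromomethyl)-2-methoxy-1-(triisopropylsilyloxy)benzene | COc1cc(CBr)ccc1O[Si](C(C)C)(C(C)C)C(C)C | intermediate
5 | (S)-4-benzyl-3-propionyloxazolidin-2-one | CCC(=O)N1[C@@H](Cc2ccccc2)COC1=O | starting material
6 | sodium (Z)-enolate of 5 | [Na+].C/C=C(\[O-])N1[C@@H](Cc2ccccc2)COC1=O | intermediate
7 | (4S)-4-benzyl-3-[(2R)-3-(3-methoxy-4-triisopropylsilyloxyphenyl)-2-methylpropanoyl]oxazolidin-2-one | O=C1OC[C@H](Cc2ccccc2)N1C(=O)[C@H](C)Cc1ccc(O[Si](C(C)C)(C(C)C)C(C)C)c(OC)c1 | intermediate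
8 | (2R)-3-(3-methoxy-4-triisopropylsilyloxyphenyl)-2-methylpropan-1-ol | OC[C@H](C)Cc1ccc(O[Si](C(C)C)(C(C)C)C(C)C)c(OC)c1 | intermediate
9 | (2R)-3-(3-methoxy-4-triisopropylsilyloxyphenyl)-2-methylpropanal | O=C[C@H](C)Cc1ccc(O[Si](C(C)C)(C(C)C)C(C)C)c(OC)c1 | intermediate
10 | methyl propiolate | C#CC(=O)OC | starting material
11 | lithium acetylide of methyl propiolate | [Li+].[C-]#CC(=O)OC | intermediate
12 | methyl (5R)-4-hydroxy-6-(3-methoxy-4-triisopropylsilyloxyphenyl)-5-methylhex-2-ynoate (C4 epimers) | COC(=O)C#CC(O)[C@H](C)Cc1ccc(O[Si](C(C)C)(C(C)C)C(C)C)c(OC)c1 | intermediate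
13 | methyl (2E,5R)-4-hydroxy-3-methoxy-6-(3-methoxy-4-triisopropylsilyloxyphenyl)-5-methylhex-2-enoate | COC(=O)/C=C(/OC)C(O)[C@H](C)Cc1ccc(O[Si](C(C)C)(C(C)C)C(C)C)c(OC)c1 | intermediate
14 | 4-methoxy-5-[(2R)-1-(3-methoxy-4-triisopropylsilyloxyphenyl)propan-2-yl]furan-2(5H)-one (C5 epimers) | COC1=CC(=O)OC1[C@H](C)Cc1ccc(O[Si](C(C)C)(C(C)C)C(C)C)c(OC)c1 | intermediate
15 | allyl acrylate | C=CC(=O)OCC=C | starting material
16 | lithium 4-methoxy-5-[(2R)-1-(3-methoxy-4-triisopropylsilyloxyphenyl)propan-2-yl]furan-2-olate | [Li+].[O-]c1cc(OC)c(o1)[C@H](C)Cc1ccc(O[Si](C(C)C)(C(C)C)C(C)C)c(OC)c1 | intermediate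
17 | lithium ester enolate of allyl 3-{(2R)-3-methoxy-5-oxo-2-[(2R)-1-(3-methoxy-4-triisopropylsilyloxyphenyl)propan-2-yl]-2,5-dihydrofuran-2-yl}propanoate | [Li+].C=CCOC([O-])=CC[C@@]1(OC(=O)C=C1OC)[C@H](C)Cc1ccc(O[Si](C(C)C)(C(C)C)C(C)C)c(OC)c1 | intermediate
18 | lithium (1S,4R)-2-(allyloxycarbonyl)-5-methoxy-4-[(2R)-1-(3-methoxy-4-triisopropylsilyloxyphenyl)propan-2-yl]-7-oxabicyclo[2.2.1]hept-5-en-1-olate (C2 epimers) | [Li+].[O-][C@@]12C=C(OC)[C@@](O1)(CC2C(=O)OCC=C)[C@H](C)Cc1ccc(O[Si](C(C)C)(C(C)C)C(C)C)c(OC)c1 | intermediate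
19 | allyl (5R)-5-hydroxy-4-methoxy-2-oxo-5-[(2R)-1-(3-methoxy-4-triisopropylsilyloxyphenyl)propan-2-yl]cyclohex-3-ene-1-carboxylate (C1 epimers) | C=CCOC(=O)C1C[C@@](O)([C@H](C)Cc2ccc(O[Si](C(C)C)(C(C)C)C(C)C)c(OC)c2)C(OC)=CC1=O | intermediate
20 | allyl (5R)-1-allyl-5-hydroxy-4-methoxy-2-oxo-5-[(2R)-1-(3-methoxy-4-triisopropylsilyloxyphenyl)propan-2-yl]cyclohex-3-ene-1-carboxylate (C1 epimers) | C=CCOC(=O)C1(CC=C)C[C@@](O)([C@H](C)Cc2ccc(O[Si](C(C)C)(C(C)C)C(C)C)c(OC)c2)C(OC)=CC1=O | intermediate
21 | (4S)-2-allyl-4-hydroxy-5-methoxy-4-[(2R)-1-(3-methoxy-4-triisopropylsilyloxyphenyl)propan-2-yl]cyclohexa-2,5-dien-1-one | C=CCC1=C[C@@](O)([C@H](C)Cc2ccc(O[Si](C(C)C)(C(C)C)C(C)C)c(OC)c2)C(OC)=CC1=O | intermediate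
22 | (4S)-2-allyl-4,5-dimethoxy-4-[(2R)-1-(3-methoxy-4-triisopropylsilyloxyphenyl)propan-2-yl]cyclohexa-2,5-dien-1-one | C=CCC1=C[C@@](OC)([C@H](C)Cc2ccc(O[Si](C(C)C)(C(C)C)C(C)C)c(OC)c2)C(OC)=CC1=O | intermediate
23 | (4S)-2-allyl-4-[(2R)-1-(4-hydroxy-3-methoxyphenyl)propan-2-yl]-4,5-dimethoxycyclohexa-2,5-dien-1-one (CNP0370214.1) | C=CCC1=C[C@@](OC)([C@H](C)Cc2ccc(O)c(OC)c2)C(OC)=CC1=O | target

**Step count**
Total steps: 13. Longest linear sequence: 13 steps (1 to 23; the auxiliary 5, methyl propiolate 10 and allyl acrylate 15 enter as purchased materials).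

**Steps most likely to fail**

1. Step 9 (the step that carries the new-method label). The acrylate may oligomerise under anionic conditions, the sequence may stall by proton transfer after the Michael addition, facial discrimination at the furanolate carbon may be weak, or the product may dehydrate and aromatise on acidic work-up. The fallback uses known chemistry and sets out from 14. Silylation of the furanolate (LiN(i-Pr)2, t-BuMe2SiCl, THF, −78 °C) should give 2-(tert-butyldimethylsilyloxy)-4-methoxy-5-[(2R)-1-Ar-propan-2-yl]furan F1. A thermal Diels–Alder reaction of this electron-rich furan with allyl acrylate 15 (toluene, rt to 60 °C) should give the silyl ketal allyl (1R,4R)-1-(tert-butyldimethylsilyloxy)-5-methoxy-4-[(2R)-1-Ar-propan-2-yl]-7-oxabicyclo[2.2.1]hept-5-ene-2-carboxylate F2, with the nucleophilic C5 terminus bonded to the acrylate β-carbon. Mild hydrolysis of the silyl ketal (PPTS, wet THF, 0 °C) opens the oxygen bridge and the route is rejoined at 19. The bulk of the silyl group offers an extra means of tuning the facial selectivity.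

2. Step 11. β-Hydride elimination may occur toward the side-chain CH2 to give an exocyclic diene, a palladium hydride may move the terminal alkene into conjugation, or reductive elimination may give the 2,2-diallyl ketone. The fallback sets out from 19 and carries the allyl group as a masked propargyl group. Alkylation with 3-bromo-1-(trimethylsilyl)prop-1-yne (K2CO3, acetone) should give allyl (5R)-5-hydroxy-4-methoxy-2-oxo-5-[(2R)-1-Ar-propan-2-yl]-1-[3-(trimethylsilyl)prop-2-yn-1-yl]cyclohex-3-ene-1-carboxylate F3. The same Pd(OAc)2/dppe conditions, for which 2-alkynyl side chains are the best-precedented substrates for endocyclic elimination, should give (4S)-4-hydroxy-5-methoxy-4-[(2R)-1-Ar-propan-2-yl]-2-[3-(trimethylsilyl)prop-2-yn-1-yl]cyclohexa-2,5-dien-1-one F4. C-Desilylation (K2CO3 cat., MeOH, 0 °C) should give (4S)-4-hydroxy-5-methoxy-4-[(2R)-1-Ar-propan-2-yl]-2-(prop-2-yn-1-yl)cyclohexa-2,5-dien-1-one F5. Semihydrogenation (Pd/CaCO3 poisoned with Pb(OAc)2, quinoline, H2, EtOAc) then rejoins the route at 21.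

3. Step 12. The hindered tertiary alkoxide may alkylate slowly, the aryl silyl ether may be lost under basic conditions and the freed phenoxide methylated, or the dienone may degrade under the alkoxide. The fallback sets out from 20 and methylates the neutral alcohol before the dienone exists. MeOTf with 2,6-di-tert-butyl-4-methylpyridine (CH2Cl2, 0 °C to rt) forms no alkoxide, so no retro-Claisen cleavage is possible, and should give allyl (5R)-1-allyl-4,5-dimethoxy-2-oxo-5-[(2R)-1-Ar-propan-2-yl]cyclohex-3-ene-1-carboxylate F6. The decarboxylative dehydrogenation conditions of step 11 then convert it directly into 22, where the route is rejoined.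

**Further compounds**
F1 | step 9 | 2-(tert-butyldimethylsilyloxy)-4-methoxy-5-[(2R)-1-(3-methoxy-4-triisopropylsilyloxyphenyl)propan-2-yl]furan | CC(C)(C)[Si](C)(C)Oc1cc(OC)c(o1)[C@H](C)Cc1ccc(O[Si](C(C)C)(C(C)C)C(C)C)c(OC)c1
F2 | step 9 | allyl (1R,4R)-1-(tert-butyldimethylsilyloxy)-5-methoxy-4-[(2R)-1-(3-methoxy-4-triisopropylsilyloxyphenyl)propan-2-yl]-7-oxabicyclo[2.2.1]hept-5-ene-2-carboxylate (C2 epimers) | CC(C)(C)[Si](C)(C)O[C@@]12C=C(OC)[C@@](O1)(CC2C(=O)OCC=C)[C@H](C)Cc1ccc(O[Si](C(C)C)(C(C)C)C(C)C)c(OC)c1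
F3 | step 11 | allyl (5R)-5-hydroxy-4-methoxy-2-oxo-5-[(2R)-1-(3-methoxy-4-triisopropylsilyloxyphenyl)propan-2-yl]-1-[3-(trimethylsilyl)prop-2-yn-1-yl]cyclohex-3-ene-1-carboxylate (C1 epimers) | C=CCOC(=O)C1(CC#C[Si](C)(C)C)C[C@@](O)([C@H](C)Cc2ccc(O[Si](C(C)C)(C(C)C)C(C)C)c(OC)c2)C(OC)=CC1=O
F4 | step 11 | (4S)-4-hydroxy-5-methoxy-4-[(2R)-1-(3-methoxy-4-triisopropylsilyloxyphenyl)propan-2-yl]-2-[3-(trimethylsilyl)prop-2-yn-1-yl]cyclohexa-2,5-dien-1-one | C[Si](C)(C)C#CCC1=C[C@@](O)([C@H](C)Cc2ccc(O[Si](C(C)C)(C(C)C)C(C)C)c(OC)c2)C(OC)=CC1=O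
F5 | step 11 | (4S)-4-hydroxy-5-methoxy-4-[(2R)-1-(3-methoxy-4-triisopropylsilyloxyphenyl)propan-2-yl]-2-(prop-2-yn-1-yl)cyclohexa-2,5-dien-1-one | C#CCC1=C[C@@](O)([C@H](C)Cc2ccc(O[Si](C(C)C)(C(C)C)C(C)C)c(OC)c2)C(OC)=CC1=O
F6 | step 12 | allyl (5R)-1-allyl-4,5-dimethoxy-2-oxo-5-[(2R)-1-(3-methoxy-4-triisopropylsilyloxyphenyl)propan-2-yl]cyclohex-3-ene-1-carboxylate (C1 epimers) | C=CCOC(=O)C1(CC=C)C[C@@](OC)([C@H](C)Cc2ccc(O[Si](C(C)C)(C(C)C)C(C)C)c(OC)c2)C(OC)=CC1=O
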